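The earlier runs and the new flask are calculated with constants of no real substance; noise was put on by code.

In this flask the smaller amount by far is the pre-initiator: 1.1 mol% on 0.53 M of free monomer comes to 0.00583 M. Each chain begun takes one pre-initiator through initiator into a living end, so pre-initiator, initiator and living ends together stay at that amount. I call it the chain ceiling: the flask cannot begin more chains than this.

| flask | free monomer | pre-initiator | remark | time |
|---|---|---|---|---|
| north-east | 0.36 M | 1.1 mol% | run made earlier |  |
| west | 0.80 M | 1.1 mol% | run made earlier |  |
| south | 0.53 M | 1.7 mol% | run made earlier |  |
| flask | 0.53 M | 1.1 mol% |  | 5.0 min |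

- north-east (time / min: monomer in chains / %, free monomer / %): 1.33: 0.5, 98.8; 2.50: 1.0, 99.7; 4.00: 2.6, 96.2; 5.00: 7.9, 93.0
- west (time / min: monomer in chains / %, free monomer / %): 0.417: 0, 101.3; 1.00: 1.1, 99.0; 2.00: 3.4, 98.2; 5.00: 24.0, 76.2
- south (time / min: monomer in chains / %, free monomer / %): 1.33: 0.5, 100.0; 2.50: 3.0, 94.5; 4.00: 10.8, 88.2; 5.00: 20.1, 79.7

(readings scatter by 1 percentage point)

- the average divides the monomer in chains by the number of chains begun, living and dead together
- the analysis behind the earlier runs scatters by 1 percentage point, standard deviation
- on the list of suspects stand: pre-initiator <-> initiator; free monomer + living end -> monomer in chains + living end; free monomer + initiator -> living end + monomer in chains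
- the earlier runs do not show the number of chains; that part of a forecast is a guess

1. average number of monomer units in a chain (chains begun, living or dead) at 5.0 min
2. part of the free monomer that has reacted at 5.0 min

First I need the conversion, and I reach it in two ways. For each run I take the mean of what the chains gained and the free monomer lost at 5.00 min, and form the logarithm of charged over left. The first way stays at the flask's loading: north-east gives 0.0774 and west 0.273, and interpolating between them on logarithmic scales gives the flask 13.3%. The second way uses a different run: south has the flask's free monomer, and I scale its 0.226 down by the ratio of loadings, which gives 13.6%. The two stand 0.3 percentage points apart, with readings that scatter by 1 point, so I commit to 13.4%.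

Dividing the monomer in chains by the ceiling gives a floor of 12.2 units per chain. That floor counts every pre-initiator as a chain from the start, and here the readings part from it. In south the monomer in chains grows by a factor of 6.70 between 2.50 min and 5.00 min, more than the 2 that a steady number of ends would give. I read this in south as an induction period, and I expect the same in the flask, so the floor is what cheats, and I expect the flask's chain length above it by an amount the runs do not show.

The forecast gives 13% and a chain length of 40, and says of the rise above the floor: “The size of that increase is essentially a guess.”

The flask gives a chain length of 193 at a conversion of 13.2%.

    pre-initiator ⇌ initiator (K = 0.360, k = 0.0470 min⁻¹)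
    free monomer + living end → monomer in chains + living end, rate k2*[living end]*[free monomer] (k = 200 M⁻¹ min⁻¹)
    free monomer + initiator → living end + monomer in chains (k = 0.360 M⁻¹ min⁻¹)

At 5.00 min the flask holds 3.63 × 10⁻⁴ M of living end, and pre-initiator stands at 83.2% of its own charge. Those living ends are 6.22% of the chain ceiling. The neighbouring flask with 2.1 M of free monomer, at the same loading, has a ceiling of 0.0231 M. Its 0.00254 M of living end at 5.00 min fill 11.0% of that ceiling, and its chain length is 583.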